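Per unit of substrate charged, grey and red differ in the coupling partner they receive.

    substrate + coupling partner → intermediate + by-product (k1 = 0.688 M⁻¹ s⁻¹)
    intermediate → target (k2 = 0.0199 s⁻¹)
    coupling partner + by-product ⇌ idle adduct, settled at all times (K3 = 287 M⁻¹)
    target + by-product → side product (k4 = 0.530 M⁻¹ s⁻¹)
    intermediate → decomposed reagent (k5 = 7.00 × 10⁻⁴ s⁻¹)

common to all: substrate 10 mM; time 1.5 min
- grey: coupling partner 1.80 equiv
- red: coupling partner 5.40 equiv

- amounts and yields of by-product count idle adduct too
- run time (grey): 1.5 min

- which of these there is most of at the end, counted by the substrate in it, grey (substrate / intermediate / target / side product)
- which of these there is most of at the end, counted by the substrate in it, red (substrate / intermediate / target / side product)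
- final amount of the leader among these, as a percentage of the substrate charged, in grey
- final amount of the leader among these, as a percentage of the substrate charged, in red

Each turnover spends one coupling partner, and the by-product it releases can bind one more as idle adduct. The partner price is the free coupling partner lost per substrate turned over. With price c, e equivalents, and τ (the step-one constant times substrate charge times time) equal to 0.619, the fraction of substrate left is (e − c)/(e·exp((e − c)τ) − c). Two extreme versions of grey solve by hand: by-product never bound, price one, leaves 40.9 %; every by-product bound, price two, leaves 48.8 %.

Grey itself lies between these two. At the charge, adduct stands to free by-product as 5.2 to one in grey, so the price, one plus the bound share, is 1.84; in red it is 1.94. This reckoning turns over 52.4 % in grey, leaving 47.6 % substrate, and 92.2 % in red.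

Turnover is then taken as pseudo-first-order, with constants 0.495 min⁻¹ in grey and 1.70 min⁻¹ in red, which give those remainders. Decomposition is dropped, since the half-life of intermediate by step two, 0.58 min, is far shorter than its half-life by step five, 17 min. That leaves intermediate at 21.9 % in grey and 29.8 % in red. Grey's side product, reckoned from free by-product, comes to 0.619 %. So grey is led by substrate and red by target, at 62.3 %.

The forecast names substrate at 46 % in grey and target at 65 % in red, lower than this reckoning in grey and higher in red. Its grounds: “the by-product ties up free coupling partner as idle adduct”.

The flasks end as the forecast named them: grey with substrate at 46.9 %, red with target at 61.8 %. With 50 % of grey's coupling partner still free at the end, the price reckoned for that moment is 1.72, lower than the 1.84 reckoned at the charge. A neighbour of grey charged with 1.10 equiv has a price at the charge of 1.76, and the same formula leaves 64.1 % substrate. That neighbour ends with 63.3 % substrate.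

The constants belong to no real substance.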